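**Retrosynthetic overview** (ring: C1 = C=O, C2 = C–OAc, C3 = C–Me, C4 = CH–OH, C5 = CH2, C6 = alkylidene carbon; side chain: C2' = alkene carbon, C3' = carbinol)
1. End game: TBS off C4–OH; enol acetate from the diosphenol (PMB removed with DDQ); angelate by DMAP-free mixed-anhydride acylation; prenyl terminus by cross-metathesis of an allyl group.
2. C3'–C4' bond and the (S)-carbinol: Brown asymmetric allylation of the (E)-enal 18.
3. Key C6–C2' bond: intermolecular aldol of the lithium enolate of ring ketone 12 with 1,1-dimethoxyacetone, then E1cB dehydration to the exocyclic (E)-alkene and acetal hydrolysis.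
4. Ring ketone 12: Stork–Danheiser transposition (MeLi) of a vinylogous ester whose α'-oxygen (future C4, R) comes from enolate hydroxylation and lipase resolution; the C2 oxygen from Rh-carbenoid O–H insertion.
5. Rings: the single carbocycle is present from the start (cyclohexane-1,3-dione); no ring is formed.

Assumption: lipase PS hydrolyses the (R)-acetate of rac-8 first (Kazlauskas rule); the configuration of 9 is confirmed by Mosher ester analysis before going on.

**Step 1**
Reactants: 1 cyclohexane-1,3-dione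
Product: 2 2-diazocyclohexane-1,3-dione
Conditions: p-ABSA, Et3N, MeCN, 0 °C to rt
Reagents that add atoms: 4-acetamidobenzenesulfonyl azide (p-ABSA), CC(=O)Nc1ccc(cc1)S(=O)(=O)N=[N+]=[N-]
Why: Regitz diazo transfer to the acidic C2 of the 1,3-dione; no stereocentre is involved.

**Step 2**
Reactants: 2 2-diazocyclohexane-1,3-dione; 3 (4-methoxyphenyl)methanol
Product: 4 3-hydroxy-2-[(4-methoxybenzyl)oxy]cyclohex-2-en-1-one
Conditions: Rh2(OAc)4 (1 mol %), 3 (3 equiv), PhH, 80 °C
Reagents that add atoms: none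
Why: Rh(II)-carbenoid O–H insertion into the benzylic alcohol puts the future enol oxygen on C2 as its PMB ether, and under Rh catalysis it outruns Wolff rearrangement.

**Step 3**
Reactants: 4 3-hydroxy-2-[(4-methoxybenzyl)oxy]cyclohex-2-en-1-one
Product: 5 3-methoxy-2-[(4-methoxybenzyl)oxy]cyclohex-2-en-1-one
Conditions: TMSCHN2, PhMe/MeOH (4:1), 0 °C to rt
Reagents that add atoms: (trimethylsilyl)diazomethane, C[Si](C)(C)C=[N+]=[N-]
Why: O-methylation of the vinylogous acid; the dione is symmetrical, so only one vinylogous ester can form.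

**Step 4**
Reactants: 5 3-methoxy-2-[(4-methoxybenzyl)oxy]cyclohex-2-en-1-one
Product: 8 rac-6-acetoxy-3-methoxy-2-[(4-methoxybenzyl)oxy]cyclohex-2-en-1-one, via lithium dienolate 6 (not isolated), via lithium alkoxide 7 (not isolated)
Conditions: LDA, THF, −78 °C; (±)-Davis oxaziridine, −78 °C; then Ac2O, −78 to 0 °C
Reagents that add atoms: 3-phenyl-2-(phenylsulfonyl)oxaziridine, O=S(=O)(N1OC1c2ccccc2)c3ccccc3; acetic anhydride, CC(=O)OC(C)=O
Why: Kinetic α'-deprotonation of the vinylogous ester and Davis enolate hydroxylation put oxygen on C6 (racemic), and the alkoxide is trapped as the acetate needed for the resolution.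

**Step 5**
Reactants: 8 rac-6-acetoxy-3-methoxy-2-[(4-methoxybenzyl)oxy]cyclohex-2-en-1-one
Product: 9 (6R)-6-hydroxy-3-methoxy-2-[(4-methoxybenzyl)oxy]cyclohex-2-en-1-one
Conditions: Amano lipase PS, pH 7 phosphate buffer/MTBE, 30 °C, to about 45% conversion
Reagents that add atoms: none
Why: Lipase kinetic resolution by enantioselective ester hydrolysis releases the (R)-alcohol (the future C4 stereocentre), while the (S)-acetate stays unchanged and is removed by chromatography.

**Step 6**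
Reactants: 9 (6R)-6-hydroxy-3-methoxy-2-[(4-methoxybenzyl)oxy]cyclohex-2-en-1-one
Product: 10 (6R)-6-[(tert-butyldimethylsilyl)oxy]-3-methoxy-2-[(4-methoxybenzyl)oxy]cyclohex-2-en-1-one
Conditions: TBSCl, imidazole, DMF, rt
Reagents that add atoms: tert-butyldimethylsilyl chloride, CC(C)(C)[Si](C)(C)Cl
Why: Silylation of the secondary α-hydroxy ketone under mild conditions; the C–O stereocentre is not touched.

**Step 7**
Reactants: 10 (6R)-6-[(tert-butyldimethylsilyl)oxy]-3-methoxy-2-[(4-methoxybenzyl)oxy]cyclohex-2-en-1-one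
Product: 12 (4R)-4-[(tert-butyldimethylsilyl)oxy]-2-[(4-methoxybenzyl)oxy]-3-methylcyclohex-2-en-1-one, via lithium tertiary alkoxide 11 (not isolated)
Conditions: MeLi, THF, −78 to 0 °C; then 1 M HCl, THF, 0 °C
Reagents that add atoms: methyllithium, [Li]C; water, O
Why: Stork–Danheiser sequence: 1,2-addition of MeLi to the vinylogous ester carbonyl, then acid hydrolysis of the enol ether with loss of the tertiary hydroxyl gives the transposed 3-methyl enone; the silyloxy carbon becomes C4 with its (R) configuration unchanged.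

**Step 8**
Reactants: 12 (4R)-4-[(tert-butyldimethylsilyl)oxy]-2-[(4-methoxybenzyl)oxy]-3-methylcyclohex-2-en-1-one; 13 1,1-dimethoxypropan-2-one
Product: 15 (4R)-4-[(tert-butyldimethylsilyl)oxy]-6-(2-hydroxy-1,1-dimethoxypropan-2-yl)-2-[(4-methoxybenzyl)oxy]-3-methylcyclohex-2-en-1-one (diastereomer mixture), via lithium enolate 14 (not isolated)
Conditions: LDA, THF, −78 °C; 13, −78 °C; AcOH/THF quench at −78 °C
Reagents that add atoms: none
Why: Intermolecular aldol addition: C6 carries the only α-hydrogens of 12, and its lithium enolate adds to the activated α,α-dialkoxy ketone to form the key C6–C2' bond; the two new stereocentres do not matter because both become sp2 in step 9.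

**Step 9**
Reactants: 15 aldol adduct
Product: 17 (4R,6E)-4-[(tert-butyldimethylsilyl)oxy]-6-(1,1-dimethoxypropan-2-ylidene)-2-[(4-methoxybenzyl)oxy]-3-methylcyclohex-2-en-1-one, via tertiary mesylate 16 (not isolated)
Conditions: MsCl, Et3N, CH2Cl2, 0 °C; then DBU, 0 °C to rt
Reagents that add atoms: none
Why: E1cB elimination through the mesylate: only C6–H is acidic, so the alkene forms in conjugation, and the bulky CH(OMe)2 group takes the position away from the ring carbonyl (E), which is expected to be both the kinetic and the thermodynamic outcome; any minor Z isomer is removed by chromatography.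

**Step 10**
Reactants: 17 (E)-enone acetal
Product: 18 (2E)-2-[(5R)-5-[(tert-butyldimethylsilyl)oxy]-3-[(4-methoxybenzyl)oxy]-4-methyl-2-oxocyclohex-3-en-1-ylidene]propanal
Conditions: TsOH·H2O (cat.), acetone/H2O (10:1), 0 °C to rt
Reagents that add atoms: water, O
Why: Mild acid-catalysed hydrolysis of the dimethyl acetal gives the aldehyde; the secondary TBS ether and the PMB enol ether survive, and the E-enal cannot cyclise onto the ring ketone.

**Step 11**
Reactants: 18 (E)-enal
Product: 20 (4R,6E)-4-[(tert-butyldimethylsilyl)oxy]-6-[(3S)-3-hydroxyhex-5-en-2-ylidene]-2-[(4-methoxybenzyl)oxy]-3-methylcyclohex-2-en-1-one, via diisopinocampheylborinate ester 19 (not isolated)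
Conditions: (−)-Ipc2BOMe, allylMgBr, Et2O, 0 °C to rt; then 18, −78 °C; ethanolamine work-up
Reagents that add atoms: allylmagnesium bromide, C=CC[Mg]Br (allyl delivered as (−)-B-allyldiisopinocampheylborane)
Why: Brown asymmetric carbonyl allylation through a chair six-membered transition state: the (+)-α-pinene-derived reagent attacks the Si face of the aldehyde and sets the (S)-carbinol, the aldehyde reacts far faster than the conjugated ketone at −78 °C, and the non-oxidative work-up spares the enone.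

**Step 12**
Reactants: 20 homoallylic alcohol; 21 2-methylbut-2-ene
Product: 22 (4R,6E)-4-[(tert-butyldimethylsilyl)oxy]-6-[(3S)-3-hydroxy-6-methylhept-5-en-2-ylidene]-2-[(4-methoxybenzyl)oxy]-3-methylcyclohex-2-en-1-one
Conditions: Grubbs II (5 mol %), 21/CH2Cl2 (1:1), 40 °C, sealed tube
Reagents that add atoms: none
Why: Olefin cross-metathesis of the terminal alkene with excess 2-methylbut-2-ene gives the prenyl terminus; the tetrasubstituted and electron-poor alkenes are inert to the catalyst.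

**Step 13**
Reactants: 22 prenyl carbinol; 23 angelic acid
Product: 24 (2E,3S)-2-[(5R)-5-[(tert-butyldimethylsilyl)oxy]-3-[(4-methoxybenzyl)oxy]-4-methyl-2-oxocyclohex-3-en-1-ylidene]-6-methylhept-5-en-3-yl (2Z)-2-methylbut-2-enoate
Conditions: 23, 2,4,6-trichlorobenzoyl chloride, Et3N, PhMe, rt; then 22, 80 °C (no DMAP)
Reagents that add atoms: none
Why: Yamaguchi-type mixed-anhydride esterification run without DMAP, the protocol known to keep the Z geometry of the angelate; O-acylation leaves the carbinol configuration unchanged.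

**Step 14**
Reactants: 24 angelate PMB ether
Product: 25 (2E,3S)-2-[(5R)-5-[(tert-butyldimethylsilyl)oxy]-3-hydroxy-4-methyl-2-oxocyclohex-3-en-1-ylidene]-6-methylhept-5-en-3-yl (2Z)-2-methylbut-2-enoate
Conditions: DDQ, CH2Cl2/pH 7 buffer (10:1), 0 °C to rt
Reagents that add atoms: none
Why: Oxidative cleavage of the PMB ether frees the diosphenol (enol of the 1,2-dione) without touching the silyl ether, the esters or the alkenes.

**Step 15**
Reactants: 25 diosphenol
Product: 26 (2E,3S)-2-[(5R)-3-acetoxy-5-[(tert-butyldimethylsilyl)oxy]-4-methyl-2-oxocyclohex-3-en-1-ylidene]-6-methylhept-5-en-3-yl (2Z)-2-methylbut-2-enoate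
Conditions: Ac2O, pyridine, CH2Cl2, 0 °C
Reagents that add atoms: acetic anhydride, CC(=O)OC(C)=O
Why: O-acetylation of the acidic enol, the only free hydroxyl, gives the enol acetate.

**Step 16**
Reactants: 26 enol acetate TBS ether
Product: 27 (2E,3S)-2-[(5R)-3-acetoxy-5-hydroxy-4-methyl-2-oxocyclohex-3-en-1-ylidene]-6-methylhept-5-en-3-yl (2Z)-2-methylbut-2-enoate
Conditions: HF·pyridine, pyridine, THF, 0 °C to rt
Reagents that add atoms: none
Why: Fluoride desilylation under buffered acidic conditions frees the C4 hydroxyl; under these conditions the enol acetate and the allylic angelate neither migrate nor hydrolyse.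

**Compound list**
1 | cyclohexane-1,3-dione | O=C1CCCC(=O)C1 | starting material
2 | 2-diazocyclohexane-1,3-dione | [N-]=[N+]=C1C(=O)CCCC1=O | intermediate
3 | (4-methoxyphenyl)methanol | COc1ccc(CO)cc1 | starting material
4 | 3-hydroxy-2-[(4-methoxybenzyl)oxy]cyclohex-2-en-1-one | OC1=C(OCc2ccc(OC)cc2)C(=O)CCC1 | intermediate
5 | 3-methoxy-2-[(4-methoxybenzyl)oxy]cyclohex-2-en-1-one | COC1=C(OCc2ccc(OC)cc2)C(=O)CCC1 | intermediate
6 | lithium 5-methoxy-6-[(4-methoxybenzyl)oxy]cyclohexa-1,5-dien-1-olate (not isolated) | [Li]OC1=CCCC(OC)=C1OCc2ccc(OC)cc2 | intermediate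
7 | lithium alkoxide of rac-6-hydroxy-3-methoxy-2-[(4-methoxybenzyl)oxy]cyclohex-2-en-1-one (not isolated) | [Li]OC1CCC(OC)=C(OCc2ccc(OC)cc2)C1=O | intermediate
8 | rac-6-acetoxy-3-methoxy-2-[(4-methoxybenzyl)oxy]cyclohex-2-en-1-one | CC(=O)OC1CCC(OC)=C(OCc2ccc(OC)cc2)C1=O | intermediate
9 | (6R)-6-hydroxy-3-methoxy-2-[(4-methoxybenzyl)oxy]cyclohex-2-en-1-one | O=C1[C@H](O)CCC(OC)=C1OCc2ccc(OC)cc2 | intermediate
10 | (6R)-6-[(tert-butyldimethylsilyl)oxy]-3-methoxy-2-[(4-methoxybenzyl)oxy]cyclohex-2-en-1-one | O=C1[C@H](O[Si](C)(C)C(C)(C)C)CCC(OC)=C1OCc2ccc(OC)cc2 | intermediate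
11 | lithium (6R)-6-[(tert-butyldimethylsilyl)oxy]-3-methoxy-2-[(4-methoxybenzyl)oxy]-1-methylcyclohex-2-en-1-olate, both C1 epimers (not isolated) | [Li]OC1(C)[C@H](O[Si](C)(C)C(C)(C)C)CCC(OC)=C1OCc2ccc(OC)cc2 | intermediate
12 | (4R)-4-[(tert-butyldimethylsilyl)oxy]-2-[(4-methoxybenzyl)oxy]-3-methylcyclohex-2-en-1-one | O=C1CC[C@@H](O[Si](C)(C)C(C)(C)C)C(C)=C1OCc2ccc(OC)cc2 | intermediate
13 | 1,1-dimethoxypropan-2-one | CC(=O)C(OC)OC | starting material
14 | lithium enolate of 12 (C1–OLi, C1=C6; not isolated) | [Li]OC1=CC[C@@H](O[Si](C)(C)C(C)(C)C)C(C)=C1OCc2ccc(OC)cc2 | intermediate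
15 | (4R)-4-[(tert-butyldimethylsilyl)oxy]-6-(2-hydroxy-1,1-dimethoxypropan-2-yl)-2-[(4-methoxybenzyl)oxy]-3-methylcyclohex-2-en-1-one, diastereomer mixture | COC(OC)C(C)(O)C1C[C@@H](O[Si](C)(C)C(C)(C)C)C(C)=C(OCc2ccc(OC)cc2)C1=O | intermediate
16 | tertiary methanesulfonate of 15 (not isolated) | COC(OC)C(C)(OS(C)(=O)=O)C1C[C@@H](O[Si](C)(C)C(C)(C)C)C(C)=C(OCc2ccc(OC)cc2)C1=O | intermediate
17 | (4R,6E)-4-[(tert-butyldimethylsilyl)oxy]-6-(1,1-dimethoxypropan-2-ylidene)-2-[(4-methoxybenzyl)oxy]-3-methylcyclohex-2-en-1-one | COC(OC)/C(C)=C1\C[C@@H](O[Si](C)(C)C(C)(C)C)C(C)=C(OCc2ccc(OC)cc2)C1=O | intermediate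
18 | (2E)-2-[(5R)-5-[(tert-butyldimethylsilyl)oxy]-3-[(4-methoxybenzyl)oxy]-4-methyl-2-oxocyclohex-3-en-1-ylidene]propanal | O=C/C(C)=C1\C[C@@H](O[Si](C)(C)C(C)(C)C)C(C)=C(OCc2ccc(OC)cc2)C1=O | intermediate
19 | B,B-diisopinocampheylborinate ester of 20 (not isolated) | C=CC[C@H](OB([C@@H]3C[C@@H]4C[C@H]([C@H]3C)C4(C)C)[C@@H]5C[C@@H]6C[C@H]([C@H]5C)C6(C)C)/C(C)=C1\C[C@@H](O[Si](C)(C)C(C)(C)C)C(C)=C(OCc2ccc(OC)cc2)C1=O | intermediate
20 | (4R,6E)-4-[(tert-butyldimethylsilyl)oxy]-6-[(3S)-3-hydroxyhex-5-en-2-ylidene]-2-[(4-methoxybenzyl)oxy]-3-methylcyclohex-2-en-1-one | C=CC[C@H](O)/C(C)=C1\C[C@@H](O[Si](C)(C)C(C)(C)C)C(C)=C(OCc2ccc(OC)cc2)C1=O | intermediate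
21 | 2-methylbut-2-ene | CC=C(C)C | starting material
22 | (4R,6E)-4-[(tert-butyldimethylsilyl)oxy]-6-[(3S)-3-hydroxy-6-methylhept-5-en-2-ylidene]-2-[(4-methoxybenzyl)oxy]-3-methylcyclohex-2-en-1-one | CC(C)=CC[C@H](O)/C(C)=C1\C[C@@H](O[Si](C)(C)C(C)(C)C)C(C)=C(OCc2ccc(OC)cc2)C1=O | intermediate
23 | angelic acid, (2Z)-2-methylbut-2-enoic acid | C/C=C(/C)C(=O)O | starting material
24 | (2E,3S)-2-[(5R)-5-[(tert-butyldimethylsilyl)oxy]-3-[(4-methoxybenzyl)oxy]-4-methyl-2-oxocyclohex-3-en-1-ylidene]-6-methylhept-5-en-3-yl (2Z)-2-methylbut-2-enoate | C/C=C(/C)C(=O)O[C@@H](CC=C(C)C)/C(C)=C1\C[C@@H](O[Si](C)(C)C(C)(C)C)C(C)=C(OCc2ccc(OC)cc2)C1=O | intermediate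
25 | (2E,3S)-2-[(5R)-5-[(tert-butyldimethylsilyl)oxy]-3-hydroxy-4-methyl-2-oxocyclohex-3-en-1-ylidene]-6-methylhept-5-en-3-yl (2Z)-2-methylbut-2-enoate | C/C=C(/C)C(=O)O[C@@H](CC=C(C)C)/C(C)=C1\C[C@@H](O[Si](C)(C)C(C)(C)C)C(C)=C(O)C1=O | intermediate
26 | (2E,3S)-2-[(5R)-3-acetoxy-5-[(tert-butyldimethylsilyl)oxy]-4-methyl-2-oxocyclohex-3-en-1-ylidene]-6-methylhept-5-en-3-yl (2Z)-2-methylbut-2-enoate | C/C=C(/C)C(=O)O[C@@H](CC=C(C)C)/C(C)=C1\C[C@@H](O[Si](C)(C)C(C)(C)C)C(C)=C(OC(C)=O)C1=O | intermediate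
27 | (2E,3S)-2-[(5R)-3-acetoxy-5-hydroxy-4-methyl-2-oxocyclohex-3-en-1-ylidene]-6-methylhept-5-en-3-yl (2Z)-2-methylbut-2-enoate | C/C=C(/C)C(=O)O[C@@H](CC=C(C)C)/C(C)=C1\C[C@@H](O)C(C)=C(OC(C)=O)C1=O | target

**Totals:** 16 steps; longest linear sequence 16 steps (1 to 27).

**Steps most likely to fail, with fallbacks**

Step 5 (enzymatic resolution: rate, selectivity and sense on this substituted acetate are not known in advance). The fallback replaces resolution by catalytic asymmetric oxidation; it sets out from 5 and comes back at 10. Enolisation of 5 with LDA and silylation with TBSCl gives the cross-conjugated silyl dienol ether tert-butyl({5-methoxy-6-[(4-methoxybenzyl)oxy]cyclohexa-1,5-dien-1-yl}oxy)dimethylsilane F1. Shi epoxidation (D-fructose-derived ketone, Oxone, K2CO3 buffer, MeCN/dimethoxymethane, 0 °C) should attack only the trisubstituted silyl enol ether double bond and give the silyloxy epoxide F2. This opens with 1,4-silyl shift (Rubottom) to the (R)-silyloxy ketone 10; any desilylated material is 9 and is silylated as in step 6. The facial sense is assigned by analogy with 1-arylcyclohexenes, and the enantiomeric ketone catalyst is used if it proves opposite.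

Step 9 (elimination of a hindered tertiary aldol: retro-aldol, deconjugated alkene or an E/Z mixture). The fallback replaces aldol/dehydration by an olefination; it sets out from 12 and comes back at 17. The lithium enolate of 12 is C-phosphinylated with diethyl chlorophosphite to the diethyl phosphonite F3, which is oxidised in the same flask (air or H2O2) to diethyl [(5R)-5-[(tert-butyldimethylsilyl)oxy]-3-[(4-methoxybenzyl)oxy]-4-methyl-2-oxocyclohex-3-en-1-yl]phosphonate F4. Horner–Wadsworth–Emmons reaction of F4 with 13 (NaH, THF, 0 °C to rt) can place the double bond only between C6 and C2' and, by analogy with phosphonoacetate olefinations of 13, should favour the E isomer 17. Olefination of a ketone with a ring-substituted β-keto phosphonate is itself sluggish, so this is a second line only.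

Step 13 (acylation of a hindered allylic alcohol with angelic acid: slow reaction or Z-to-E drift to the tiglate). The fallback builds the Z-alkene on the substrate; it sets out from 22 and comes back at 24. Esterification of 22 with 2-[bis(2,2,2-trifluoroethoxy)phosphoryl]propanoic acid (DCC, cat. DMAP; nothing to isomerise) gives the phosphonopropanoate ester F5. Still–Gennari olefination of F5 with acetaldehyde (KHMDS, 18-crown-6, THF, −78 °C) gives the (Z)-2-methylbut-2-enoate 24.

**Further compounds**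
F1 | step 5 | tert-butyl({5-methoxy-6-[(4-methoxybenzyl)oxy]cyclohexa-1,5-dien-1-yl}oxy)dimethylsilane | CC(C)(C)[Si](C)(C)OC1=CCCC(OC)=C1OCc2ccc(OC)cc2
F2 | step 5 | silyloxy epoxide of F1 at the silyl enol ether double bond (C6 configured as in 10) | CC(C)(C)[Si](C)(C)O[C@@]12O[C@@H]1CCC(OC)=C2OCc3ccc(OC)cc3
F3 | step 9 | diethyl [(5R)-5-[(tert-butyldimethylsilyl)oxy]-3-[(4-methoxybenzyl)oxy]-4-methyl-2-oxocyclohex-3-en-1-yl]phosphonite | CCOP(OCC)C1C[C@@H](O[Si](C)(C)C(C)(C)C)C(C)=C(OCc2ccc(OC)cc2)C1=O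
F4 | step 9 | diethyl [(5R)-5-[(tert-butyldimethylsilyl)oxy]-3-[(4-methoxybenzyl)oxy]-4-methyl-2-oxocyclohex-3-en-1-yl]phosphonate | CCOP(=O)(OCC)C1C[C@@H](O[Si](C)(C)C(C)(C)C)C(C)=C(OCc2ccc(OC)cc2)C1=O
F5 | step 13 | (2E,3S)-2-[(5R)-5-[(tert-butyldimethylsilyl)oxy]-3-[(4-methoxybenzyl)oxy]-4-methyl-2-oxocyclohex-3-en-1-ylidene]-6-methylhept-5-en-3-yl 2-[bis(2,2,2-trifluoroethoxy)phosphoryl]propanoate | CC(C(=O)O[C@@H](CC=C(C)C)/C(C)=C1\C[C@@H](O[Si](C)(C)C(C)(C)C)C(C)=C(OCc2ccc(OC)cc2)C1=O)P(=O)(OCC(F)(F)F)OCC(F)(F)F
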